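Remark on the chemistry: locants C1–C11 are those of the target skeleton (ring C1–C6, chain C7–C11, O1/O4/O9 on C1/C4/C9) and are kept for every intermediate; the stereodescriptors in the names follow the IUPAC numbering of each compound.

## Structural features

The target is a bisabolane-type triester. A cyclohexene ring (C1–C6, trisubstituted C2=C3 alkene with a methyl on C3) carries oxygen on both allylic carbons, an angelate [(Z)-2-methylbut-2-enoate] on C1 and an acetate on C4. It is joined at C6 by a single bond to the chain C7(CH3)–C8H2–C9(OAc)–C10H=C11(CH3)2. There are five stereocentres, (1S,4R,6S,7R,9R): O1 and O4 are cis across the ring, the chain on C6 is trans to O1, C1/C6/C7 are contiguous, and C9 stands 1,3 to C7 on a freely rotating chain. The fragile parts are the angelate (it slips to the E-tiglate under nucleophilic acyl-transfer conditions and accepts nucleophiles), the C9 acetate (a prenyl-type allylic ester that ionises easily) and the ring allylic C1–O and C4–O bonds. Three secondary hydroxyls must carry two different acyl groups, so they have to be told apart. The real difficulty is C7, an exocyclic stereocentre without a functional group of its own, followed by the remote C9 carbinol. The key step exploits the fact that O1 is trans to C7 and is separated from C9 by four atoms (C1, C6, C7, C8, i.e. five bonds), so O1, C9, C8, C7, C6 and C1 can be tied into a temporary six-membered lactone, trans-fused to the cyclohexene, in which C7 is a ring atom.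

## Logic of the disconnections

**21 ⇒ 20.** The two acetyl–oxygen bonds at O4 and O9 are cut together. Both acetates are allylic and the C9 one is the most labile group in the molecule, so they are made last and in one operation. The demand is that O1 already carries its Z-enoate and that the acylation leaves it untouched.

**20 ⇒ 19.** The O4–Si bond is cut. A silyl ether is the one O4 group that survives organoaluminium, organomagnesium and borane reagents and still leaves without base. The demand is a buffered fluoride source that neither ionises the C9 allylic alcohol nor disturbs the enoate.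

**19 ⇒ 18.** The C9–H bond is cut, turning the carbinol into a conjugated ketone. C9 is too far from the ring for substrate control, whereas an enone offers an alkenyl/CH2 pair that a chiral reducing catalyst can distinguish. One stereocentre is removed. The demand is catalyst control and inertness of the enoate.

**18 ⇒ 15 + 16.** The O1–acyl bond of the Z-enoate is cut. The acylation is placed after the C9–C10 bond formation so that the enoate never meets an organomagnesium reagent, and before the C9 reduction so that O1 is the only free hydroxyl. The demand is acyl transfer without Z→E isomerisation.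

**15 ⇒ 12 + 13.** The C9–C10 bond is cut. An N-methoxy-N-methylamide at C9 stops cleanly at the ketone and brings in C10, C11 and both methyls in one step. The demand is tolerance of the free O1–H, met by a sacrificial equivalent of the organometallic 14.

**12 ⇒ 11.** The N–C9 bond is cut and O1–C9 is reconnected. The lactone stores O1 and C9 in one functional group, so O1 needs no protecting group and is released exactly when the next two steps need it. The demand is carbonyl attack without ionisation of the allylic C1–O bond.

**11 ⇒ 10.** The C7–H bond is cut. The acyclic stereocentre becomes an sp2 atom of a conformationally locked bicycle, so its configuration reduces to the direction of hydride approach. The demand is axial delivery to C7 and chemoselectivity over the C2=C3 alkene.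

**10 ⇒ 9.** The C7=C8 bond is cut, opening the lactone ring to an O1 acrylate and a C6 isopropenyl group. This is the strategic cut: it traces C8 and C9 to a three-carbon acid chloride and C7 with its methyl to the isopropenyl group of a terpene. The demand is ring closure between two poorly reactive alkenes.

**9 ⇒ 8 ⇒ 7 ⇒ 5 + 6.** The O4–Si bond, the C4–H bond and the O1–acyl bond are cut in that order. O1 is acylated while C4 is still a carbonyl, so the two ring oxygens are distinguished by oxidation state and no selective protection of a 1,4-diol is needed; the constitution of 9 is unchanged, only its assembly order. The demands are reagent-controlled hydride delivery giving the pseudoaxial C4–OH against the ring's preference for axial attack, survival of the acrylate, and a silylation free of nucleophiles.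

**5 ⇒ 3 ⇒ 1.** The C1–O bond is cut. Compound 1 supplies C6 in the correct configuration, the methyl-bearing alkene, the C4 carbonyl and the isopropenyl group. The oxygen is introduced at the γ-carbon through the extended silyl dienol ether 3 (via 2). A silyl ether is preferred to an acyl derivative because its diene is much more nucleophilic than the isopropenyl alkene and its formation needs no acid, which would aromatise the ring. The demands are γ- over α'-deprotonation, attack at the diene terminus and approach anti to the isopropenyl group.

## Other disconnections considered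

Alternative 1: The cuts are C1–C6 and C7–C8, with C1, C2, C9, C8, C7, C6 treated as a sacrificial cyclohexene.
- **Forward step.** (E)-But-2-enal A1, activated as the iminium ion of a chiral imidazolidinone salt, would undergo endo [4+2] cycloaddition with (E)-buta-1,3-dien-1-yl acetate A2 to give the cyclohexene carbaldehyde A3. Its acetoxy carbon is C1, its formyl-bearing carbon is C6 (formyl carbon = C5) and its methyl-bearing carbon is C7.
- **In favour.** Redrawing the target with C7 inside the ring shows that the endo rule (O1 cis to C5) and the E geometry of A1 (C5 trans to the C7 methyl) give exactly the C1/C6/C7 triad. Three contiguous stereocentres, including C7, would arise from two achiral bulk chemicals in one catalytic step. On stereocentres created per step this is better than the chosen key step, which creates none, and a concerted suprafacial addition is at least as secure a source of the C6/C7 relationship as a conformationally directed hydride. In absolute control the two plans are equal (catalyst versus chiral pool, both series accessible).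
- **Against.** A β-methyl enal iminium is a weak dienophile for an acyclic, moderately electron-rich diene, so slow conversion, polymerisation of A2 and loss of acetate are to be expected. More seriously, the ring of A3 is not the ring of the target. The C2=C9 alkene must be cleaved, which creates two more formyl groups beside the C5 formyl, and the three must be differentiated. C5 has to end as CH2, so the formyl carbon needs umpolung or deoxygenation after the C4–C5 bond is made. The O1 acetate lies β to the C5 aldehyde and invites E1cB loss. C3 with its methyl, C4 with its oxygen and stereocentre, C10, C11 and the C9 stereocentre would all still be missing.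
- **Comparison.** The chosen plan takes the ring, its alkene and C6 from 1 and spends its steps on oxygenation and on C7. The alternative obtains stereochemistry cheaply but spends many more steps on dismantling and re-closing rings, so in step economy it should be inferior to the 13-step sequence.

Alternative 2: The cuts are C7–CH3 and C8–C9.
- **Forward step.** A ring carrying both oxygens as silyl ethers and a vinyl group on C6, A4, would undergo zirconium-catalysed asymmetric carboalumination with trimethylaluminium A5 and a chiral bis(indenyl)ZrCl2-type catalyst, methyl adding to C7 and aluminium to C8. The primary alkylalane would be acylated in the same flask with 3-methylbut-2-enoyl chloride A6 to give enone A7.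
- **In favour.** Two C–C bonds and C7 are made in one operation without a temporary ring. A7 is the O1-triethylsilyl analogue of 15, so the sequence after the key step would be as short as or shorter than the chosen endgame; on step count after the key step, and on convergence, the alternative is the better.
- **Against.** The vinyl group sits on a secondary carbon next to a Lewis-basic allylic silyl ether, at the edge of what this carbometalation tolerates (slow insertion, competing hydroalumination, catalyst control that must match or override C6). Excess A5 and the chloroaluminium species formed can ionise the allylic C1–O and C4–O bonds. Direct acylation of the alane with an enoyl chloride is not selective: methyl groups on aluminium compete with the C8 alkyl, and the enone accepts conjugate methyl addition, so a transmetalation step would probably have to be added. A4 is not on the line from 1, because replacing isopropenyl by vinyl requires a different and longer ring synthesis.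
- **Comparison.** The alternative sets C7 by catalyst-controlled migratory insertion on a freely rotating substituent. The chosen plan sets it by hydride addition to a locked ring, which depends less on a catalyst recognising an unusual substrate. Once the preparation of A4 is counted, the two should be of comparable length.

Alternative 3: The cuts are C5–C6 and C1=C2, so the ring is formed by annulation onto a finished chain.
- **Forward step.** The chain aldehyde A8 (formyl carbon = C1, with C7 and C9 already configured) would form an enamine with a diarylprolinol silyl ether and add to but-3-en-2-one A9. Aldol condensation of the methyl ketone carbon (C2) onto C1 would give the 4-substituted cyclohex-2-enone A10.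
- **In favour.** It is metal-free and one-flask, and the fragile chain is introduced complete. It equals the chosen key step in closing one six-membered ring, and it is better in that this ring belongs to the target and that C6 is set under catalyst control.
- **Against.** A10 has its carbonyl on C3 and lacks the C3 methyl and any oxygen on C1 or C4. Methyl addition, a 1,3-oxygen transposition to C1 and a separate oxygenation of C4 would follow, with C1 and C4 set late by substrate control while the acid-sensitive C9 allylic silyl ether is present. A8 is β-branched at C7, which slows enamine formation and makes selectivity at C6 a matched/mismatched question. A8 itself needs a multistep synthesis with 1,3-related stereocentres.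
- **Comparison.** The chosen plan has the ring pattern of C1, C3, C4 and C6 in place after five steps from 1 and then grows the chain. The alternative grows the chain first and must then repair the ring oxidation pattern. It is more convergent but probably longer, and it imports C7 instead of creating it, which moves the hardest problem into the synthesis of A8.

Key step: step 6

## Route

Step 1
Reactants: 1 (S)-(+)-carvone
Product: 3 {[(5R)-2-methyl-5-(prop-1-en-2-yl)cyclohexa-1,3-dien-1-yl]oxy}trimethylsilane, via bromomagnesium dienolate 2 (not isolated)
Conditions: MeMgBr, FeCl3 (5 mol %), Et2O, −20 °C; then Me3SiCl, Et3N, DMPU, −20 °C → rt; used crude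
Reagents that add atoms: chlorotrimethylsilane, C[Si](C)(C)Cl
Why: Iron-catalysed γ-deprotonation of an enone by MeMgBr (Kharasch-type conditions) removes a ring proton γ to the carbonyl instead of adding to it, and the extended magnesium dienolate 2 is silylated on oxygen; the isopropenyl-bearing carbon is not touched, so the stereocentre of 1 is carried over (the descriptor becomes R only because ring priorities change).

Step 2
Reactants: 3 {[(5R)-2-methyl-5-(prop-1-en-2-yl)cyclohexa-1,3-dien-1-yl]oxy}trimethylsilane
Product: 5 (4R,5S)-4-hydroxy-2-methyl-5-(prop-1-en-2-yl)cyclohex-2-en-1-one, via vinyl epoxide 4 (not isolated)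
Conditions: mCPBA, NaHCO3, CH2Cl2, −40 → 0 °C; then 1 M HCl, THF, 0 °C
Reagents that add atoms: meta-chloroperoxybenzoic acid, O=C(OO)c1cccc(Cl)c1
Why: Vinylogous Rubottom oxidation: the peracid epoxidises the terminal, unsubstituted double bond of the electron-rich silyloxydiene (the α-carbon is blocked by methyl and the isopropenyl alkene is far less nucleophilic at this temperature) from the face opposite the adjacent isopropenyl group, and epoxide 4 opens with loss of silicon to the γ-hydroxy enone; the new carbinol (C1 of the target) is therefore set trans to its neighbour by steric approach control.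

Step 3
Reactants: 5 (4R,5S)-4-hydroxy-2-methyl-5-(prop-1-en-2-yl)cyclohex-2-en-1-one; 6 acryloyl chloride
Product: 7 (1R,6S)-3-methyl-4-oxo-6-(prop-1-en-2-yl)cyclohex-2-en-1-yl prop-2-enoate
Conditions: i-Pr2NEt, CH2Cl2, −78 → −20 °C
Reagents that add atoms: none
Why: O-Acylation of a secondary allylic alcohol with an acid chloride and a hindered amine; acylating while C4 is still a ketone distinguishes O1 from O4 by oxidation state, and the low temperature suppresses base-induced isomerisation of the γ-hydroxy enone and polymerisation of the acrylate.

Step 4
Reactants: 7 (1R,6S)-3-methyl-4-oxo-6-(prop-1-en-2-yl)cyclohex-2-en-1-yl prop-2-enoate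
Product: 8 (1R,4R,6S)-4-hydroxy-3-methyl-6-(prop-1-en-2-yl)cyclohex-2-en-1-yl prop-2-enoate
Conditions: (S)-2-methyl-CBS-oxazaborolidine (0.3 equiv), catecholborane, toluene, −78 °C; MeOH quench
Reagents that add atoms: none
Why: Corey–Bakshi–Shibata reduction of a cyclic enone: the (S)-oxazaborolidine binds the ketone with the methyl-substituted alkenyl carbon C3 as the large and C5H2 as the small group and should deliver hydride to give the 4R carbinol (pseudoaxial OH, cis to O1, trans to the isopropenyl group), overriding the ring's preference for axial attack; catecholborane at −78 °C reduces neither the acrylate nor the isopropenyl group.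

Step 5
Reactants: 8 (1R,4R,6S)-4-hydroxy-3-methyl-6-(prop-1-en-2-yl)cyclohex-2-en-1-yl prop-2-enoate
Product: 9 (1R,4R,6S)-4-[(tert-butyldimethylsilyl)oxy]-3-methyl-6-(prop-1-en-2-yl)cyclohex-2-en-1-yl prop-2-enoate
Conditions: TBSOTf, 2,6-lutidine, CH2Cl2, −78 °C
Reagents that add atoms: tert-butyldimethylsilyl trifluoromethanesulfonate, CC(C)(C)[Si](C)(C)OS(=O)(=O)C(F)(F)F
Why: Silylation of a secondary allylic alcohol with a silyl triflate and a non-nucleophilic pyridine base, chosen so that no nucleophile able to add to the acrylate is present; no stereocentre is affected.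

Step 6
Reactants: 9 (1R,4R,6S)-4-[(tert-butyldimethylsilyl)oxy]-3-methyl-6-(prop-1-en-2-yl)cyclohex-2-en-1-yl prop-2-enoate
Product: 10 (4aS,6R,8aR)-6-[(tert-butyldimethylsilyl)oxy]-4,7-dimethyl-4a,5,6,8a-tetrahydro-2H-chromen-2-one
Conditions: second-generation Grubbs catalyst (H2IMes)(PCy3)Cl2Ru=CHPh (10 mol %, two portions), toluene (0.005 M), 80 °C, argon purge
Reagents that add atoms: none
Why: Ring-closing olefin metathesis by the Chauvin mechanism: the ruthenium benzylidene exchanges onto one of the two terminal alkenes, the new alkylidene undergoes intramolecular [2+2] cycloaddition with the other alkene, and cycloreversion of the ruthenacyclobutane forms C7=C8 and, after turnover, releases ethene. The closest known reaction type is the ring-closing metathesis of acrylates of homoallylic alcohols bearing a 1,1-disubstituted alkene to β-methyl α,β-unsaturated δ-lactones with N-heterocyclic-carbene ruthenium catalysts. The ring closed is the six-membered lactone O1–C9–C8–C7–C6–C1, formed by joining two exocyclic alkene termini so that the new double bond is endocyclic and necessarily Z. The ring is trans-fused because O1 and the isopropenyl group are trans-diequatorial on the cyclohexene half-chair and already gauche to each other. No stereocentre is created and C1, C4 and C6 are untouched. The selectivity needed is site selectivity and cyclisation over oligomerisation: the trisubstituted, unstrained C2=C3 alkene is too hindered to enter the catalytic cycle, and high dilution with removal of ethene favours the intramolecular path. The s-cis ester rotamer needed for closure is populated at 80 °C, and the conjugated, trisubstituted product alkene is a poor metathesis partner, so the closure should not reverse.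

Step 7
Reactants: 10 (4aS,6R,8aR)-6-[(tert-butyldimethylsilyl)oxy]-4,7-dimethyl-4a,5,6,8a-tetrahydro-2H-chromen-2-one
Product: 11 (4R,4aS,6R,8aS)-6-[(tert-butyldimethylsilyl)oxy]-4,7-dimethyl-3,4,4a,5,6,8a-hexahydro-2H-chromen-2-one
Conditions: Cu(OAc)2·H2O (5 mol %), 1,2-bis(diphenylphosphino)benzene (5 mol %), (EtO)2MeSiH, t-BuOH, toluene, rt
Reagents that add atoms: none
Why: Copper hydride conjugate reduction of a β-substituted α,β-unsaturated δ-lactone: the phosphine-ligated Cu–H adds hydride to the β-carbon C7, t-BuOH protonates the copper enolate and the silane regenerates Cu–H; the trans ring fusion locks the lactone half-chair with C6–H axial, so hydride should enter C7 axially, anti to C6–H through a chair-like transition state, leaving the C7 methyl equatorial (7R), while the isolated C2=C3 alkene and the silyl ether are inert.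

Step 8
Reactants: 11 (4R,4aS,6R,8aS)-6-[(tert-butyldimethylsilyl)oxy]-4,7-dimethyl-3,4,4a,5,6,8a-hexahydro-2H-chromen-2-one
Product: 12 (3R)-3-{(1S,2S,5R)-5-[(tert-butyldimethylsilyl)oxy]-2-hydroxy-4-methylcyclohex-3-en-1-yl}-N-methoxy-N-methylbutanamide
Conditions: MeNH(OMe)·HCl, AlMe3, CH2Cl2, 0 °C → rt; aq. potassium sodium tartrate
Reagents that add atoms: N,O-dimethylhydroxylamine hydrochloride, CNOC.Cl
Why: Aminolysis of a lactone by the aluminium amide made from AlMe3 and the amine hydrochloride gives the N-methoxy-N-methylamide and frees O1–H by acyl–oxygen cleavage, so C1 keeps its configuration; attack at the carbonyl should be much faster than Lewis-acid ionisation of the allylic C1–O bond at 0 °C.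

Step 9
Reactants: 12 (3R)-3-{(1S,2S,5R)-5-[(tert-butyldimethylsilyl)oxy]-2-hydroxy-4-methylcyclohex-3-en-1-yl}-N-methoxy-N-methylbutanamide; 13 1-bromo-2-methylprop-1-ene
Product: 15 (6R)-6-{(1S,2S,5R)-5-[(tert-butyldimethylsilyl)oxy]-2-hydroxy-4-methylcyclohex-3-en-1-yl}-2-methylhept-2-en-4-one, via 2-methylprop-1-enylmagnesium bromide 14 (not isolated)
Conditions: Mg, THF, 45 °C (13 → 14, 3 equiv); then 12, THF, −20 → 0 °C; aq. NH4Cl
Reagents that add atoms: none
Why: Grignard addition to an N-methoxy-N-methylamide: the first equivalent of 14 deprotonates O1–H and a second adds to the amide to give a chelated tetrahedral magnesium intermediate that collapses to the ketone only on work-up, so no tertiary alcohol forms and no ester is yet present to compete.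

Step 10
Reactants: 15 (6R)-6-{(1S,2S,5R)-5-[(tert-butyldimethylsilyl)oxy]-2-hydroxy-4-methylcyclohex-3-en-1-yl}-2-methylhept-2-en-4-one; 16 angelic acid
Product: 18 (1S,4R,6S)-4-[(tert-butyldimethylsilyl)oxy]-3-methyl-6-[(2R)-6-methyl-4-oxohept-5-en-2-yl]cyclohex-2-en-1-yl (2Z)-2-methylbut-2-enoate, via angelic 2,4,6-trichlorobenzoic anhydride 17 (not isolated)
Conditions: 16, 2,4,6-Cl3C6H2COCl, Et3N, toluene, rt; then 15, 75 °C
Reagents that add atoms: none
Why: Yamaguchi-type esterification without a nucleophilic catalyst: the alcohol attacks the less hindered angeloyl carbonyl of mixed anhydride 17, and leaving out DMAP avoids the addition–elimination pathway that turns activated angeloyl species into the E isomer; O1–H is the only free hydroxyl and reacts at oxygen, so C1 is retained.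

Step 11
Reactants: 18 (1S,4R,6S)-4-[(tert-butyldimethylsilyl)oxy]-3-methyl-6-[(2R)-6-methyl-4-oxohept-5-en-2-yl]cyclohex-2-en-1-yl (2Z)-2-methylbut-2-enoate
Product: 19 (1S,4R,6S)-4-[(tert-butyldimethylsilyl)oxy]-6-[(2R,4R)-4-hydroxy-6-methylhept-5-en-2-yl]-3-methylcyclohex-2-en-1-yl (2Z)-2-methylbut-2-enoate
Conditions: (S)-2-methyl-CBS-oxazaborolidine (0.5 equiv), catecholborane, toluene, −78 °C; MeOH quench
Reagents that add atoms: none
Why: Corey–Bakshi–Shibata reduction of an acyclic enone with the C10=C11 alkenyl group as the large and C8H2 as the small substituent; the (S)-catalyst should give the 9R allylic alcohol by the same sense of induction as in step 4, and the angelate, silyl ether and alkenes do not react with catecholborane at −78 °C.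

Step 12
Reactants: 19 (1S,4R,6S)-4-[(tert-butyldimethylsilyl)oxy]-6-[(2R,4R)-4-hydroxy-6-methylhept-5-en-2-yl]-3-methylcyclohex-2-en-1-yl (2Z)-2-methylbut-2-enoate
Product: 20 (1S,4R,6S)-4-hydroxy-6-[(2R,4R)-4-hydroxy-6-methylhept-5-en-2-yl]-3-methylcyclohex-2-en-1-yl (2Z)-2-methylbut-2-enoate
Conditions: HF·pyridine, pyridine, THF, 0 °C → rt
Reagents that add atoms: none
Why: Fluoride cleavage of a secondary silyl ether with pyridine-buffered HF·pyridine; the buffer keeps the medium too weakly acidic to ionise the prenyl-type C9 allylic alcohol and too weakly basic to isomerise or migrate the angelate.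

Step 13
Reactants: 20 (1S,4R,6S)-4-hydroxy-6-[(2R,4R)-4-hydroxy-6-methylhept-5-en-2-yl]-3-methylcyclohex-2-en-1-yl (2Z)-2-methylbut-2-enoate
Product: 21 (1S,4R,6S)-4-acetoxy-6-[(2R,4R)-4-acetoxy-6-methylhept-5-en-2-yl]-3-methylcyclohex-2-en-1-yl (2Z)-2-methylbut-2-enoate (CNP0417294.1)
Conditions: Ac2O, pyridine, DMAP (cat.), CH2Cl2, 0 °C → rt
Reagents that add atoms: acetic anhydride, CC(=O)OC(C)=O
Why: Acetylation of both secondary allylic alcohols under pyridine/DMAP catalysis; acyl transfer occurs at oxygen, so C4 and C9 keep their configuration, and the angelate ester already in place is not activated under these conditions.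

## Compound list

1 | (S)-(+)-carvone, (5S)-2-methyl-5-(prop-1-en-2-yl)cyclohex-2-en-1-one | CC1=CC[C@@H](CC1=O)C(C)=C | starting material
2 | bromomagnesium (5R)-2-methyl-5-(prop-1-en-2-yl)cyclohexa-1,3-dien-1-olate | Br[Mg]OC1=C(C)C=C[C@@H](C1)C(C)=C | intermediate (not isolated)
3 | {[(5R)-2-methyl-5-(prop-1-en-2-yl)cyclohexa-1,3-dien-1-yl]oxy}trimethylsilane | C[Si](C)(C)OC1=C(C)C=C[C@@H](C1)C(C)=C | intermediate
4 | trimethyl{[(1R,5S,6S)-2-methyl-5-(prop-1-en-2-yl)-7-oxabicyclo[4.1.0]hept-2-en-3-yl]oxy}silane (epoxide oxygen anti to the isopropenyl group) | O1[C@@H]2[C@H]1C(C)=C(O[Si](C)(C)C)C[C@H]2C(C)=C | intermediate (not isolated)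
5 | (4R,5S)-4-hydroxy-2-methyl-5-(prop-1-en-2-yl)cyclohex-2-en-1-one (OH trans to isopropenyl) | O[C@@H]1C=C(C)C(=O)C[C@H]1C(C)=C | intermediate
6 | acryloyl chloride | C=CC(Cl)=O | starting material
7 | (1R,6S)-3-methyl-4-oxo-6-(prop-1-en-2-yl)cyclohex-2-en-1-yl prop-2-enoate | C=CC(=O)O[C@@H]1C=C(C)C(=O)C[C@H]1C(C)=C | intermediate
8 | (1R,4R,6S)-4-hydroxy-3-methyl-6-(prop-1-en-2-yl)cyclohex-2-en-1-yl prop-2-enoate | C=CC(=O)O[C@@H]1C=C(C)[C@H](O)C[C@H]1C(C)=C | intermediate
9 | (1R,4R,6S)-4-[(tert-butyldimethylsilyl)oxy]-3-methyl-6-(prop-1-en-2-yl)cyclohex-2-en-1-yl prop-2-enoate | C=CC(=O)O[C@@H]1C=C(C)[C@H](O[Si](C)(C)C(C)(C)C)C[C@H]1C(C)=C | intermediate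
10 | (4aS,6R,8aR)-6-[(tert-butyldimethylsilyl)oxy]-4,7-dimethyl-4a,5,6,8a-tetrahydro-2H-chromen-2-one (trans-fused) | O=C2O[C@@H]1C=C(C)[C@H](O[Si](C)(C)C(C)(C)C)C[C@H]1C(C)=C2 | intermediate
11 | (4R,4aS,6R,8aS)-6-[(tert-butyldimethylsilyl)oxy]-4,7-dimethyl-3,4,4a,5,6,8a-hexahydro-2H-chromen-2-one | O=C2O[C@@H]1C=C(C)[C@H](O[Si](C)(C)C(C)(C)C)C[C@H]1[C@H](C)C2 | intermediate
12 | (3R)-3-{(1S,2S,5R)-5-[(tert-butyldimethylsilyl)oxy]-2-hydroxy-4-methylcyclohex-3-en-1-yl}-N-methoxy-N-methylbutanamide | O[C@@H]1C=C(C)[C@H](O[Si](C)(C)C(C)(C)C)C[C@H]1[C@H](C)CC(=O)N(C)OC | intermediate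
13 | 1-bromo-2-methylprop-1-ene | CC(C)=CBr | starting material
14 | (2-methylprop-1-en-1-yl)magnesium bromide | CC(C)=C[Mg]Br | intermediate (not isolated)
15 | (6R)-6-{(1S,2S,5R)-5-[(tert-butyldimethylsilyl)oxy]-2-hydroxy-4-methylcyclohex-3-en-1-yl}-2-methylhept-2-en-4-one | O[C@@H]1C=C(C)[C@H](O[Si](C)(C)C(C)(C)C)C[C@H]1[C@H](C)CC(=O)C=C(C)C | intermediate
16 | angelic acid, (2Z)-2-methylbut-2-enoic acid | C/C=C(/C)C(=O)O | starting material
17 | (2Z)-2-methylbut-2-enoic 2,4,6-trichlorobenzoic anhydride | C/C=C(/C)C(=O)OC(=O)c1c(Cl)cc(Cl)cc1Cl | intermediate (not isolated)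
18 | (1S,4R,6S)-4-[(tert-butyldimethylsilyl)oxy]-3-methyl-6-[(2R)-6-methyl-4-oxohept-5-en-2-yl]cyclohex-2-en-1-yl (2Z)-2-methylbut-2-enoate | C/C=C(/C)C(=O)O[C@@H]1C=C(C)[C@H](O[Si](C)(C)C(C)(C)C)C[C@H]1[C@H](C)CC(=O)C=C(C)C | intermediate
19 | (1S,4R,6S)-4-[(tert-butyldimethylsilyl)oxy]-6-[(2R,4R)-4-hydroxy-6-methylhept-5-en-2-yl]-3-methylcyclohex-2-en-1-yl (2Z)-2-methylbut-2-enoate | C/C=C(/C)C(=O)O[C@@H]1C=C(C)[C@H](O[Si](C)(C)C(C)(C)C)C[C@H]1[C@H](C)C[C@H](C=C(C)C)O | intermediate
20 | (1S,4R,6S)-4-hydroxy-6-[(2R,4R)-4-hydroxy-6-methylhept-5-en-2-yl]-3-methylcyclohex-2-en-1-yl (2Z)-2-methylbut-2-enoate | C/C=C(/C)C(=O)O[C@@H]1C=C(C)[C@H](O)C[C@H]1[C@H](C)C[C@H](C=C(C)C)O | intermediate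
21 | (1S,4R,6S)-4-acetoxy-6-[(2R,4R)-4-acetoxy-6-methylhept-5-en-2-yl]-3-methylcyclohex-2-en-1-yl (2Z)-2-methylbut-2-enoate | C/C=C(/C)C(=O)O[C@@H]1C=C(C)[C@H](OC(C)=O)C[C@H]1[C@H](C)C[C@H](C=C(C)C)OC(C)=O | target

## Step count and least certain steps

Total step count: 13 (steps 1–13). Longest linear sequence: 13 steps from 1 to 21; 6, 13 and 16 are purchased and enter in steps 3, 9 and 10.

**Step 6 (key step).** The most likely failure is slow initiation and turnover, because one alkene is electron-poor and the other is 1,1-disubstituted; catalyst decomposition and intermolecular cross-metathesis of the acrylate would then compete with ring closure. The fallback is a relay ring-closing metathesis. It sets out from 5, which would be acylated with (2E)-octa-2,7-dienoyl chloride in place of 6 to give the (2E)-octa-2,7-dienoate of the hydroxy enone F1. The reduction of step 4 would give the C4 alcohol F2, and the silylation of step 5 the silyl ether F3. With the same ruthenium catalyst the terminal monosubstituted alkene of F3 is loaded quickly, cyclopentene is expelled, and the alkylidene is placed directly on C8, from where it closes onto the isopropenyl group. The fallback comes back to the route at 10.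

**Step 2.** The most likely failure is poor site or facial selectivity of the epoxidation: attack at the isopropenyl alkene, at the α-carbon of the dienol ether, or syn to the isopropenyl group. The fallback sets out from 3 and uses dye-sensitised photo-oxygenation (O2, tetraphenylporphyrin, visible light, CH2Cl2, −78 °C). Singlet oxygen adds in a [4+2] sense across the two ends of the silyloxydiene, anti to the isopropenyl group, to give the silyloxy endoperoxide F4, so the regiochemistry is fixed by the cycloaddition. Methanol cleaves the silyl peroxyketal to the γ-hydroperoxy enone F5, and PPh3 reduces the O–O bond. The fallback comes back at 5.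

**Step 4.** The most likely failure is incomplete override of the ring's preference for axial hydride attack, which would give the C4 epimer. The fallback sets out from 7 and accepts that preference. Luche reduction (NaBH4, CeCl3·7H2O, MeOH, −78 °C) would give the 4S alcohol F6 (OH cis to the isopropenyl group). Mitsunobu inversion with chloroacetic acid (PPh3, DIAD, toluene, 0 °C) would give the 4R chloroacetate F7. Thiourea with NaHCO3 in EtOH removes the chloroacetyl group in the presence of the acrylate. The fallback comes back at 8.

**Step 7.** The most likely failure is insufficient facial selectivity at C7, or sluggish hydride transfer to the β,β-disubstituted position, if the conformational bias of the ring is weaker than assumed. The fallback sets out from 10 and transfers the stereocontrol from the substrate to the reagent. The achiral diphosphine is replaced by an enantiopure biaryl diphosphine (DTBM-SEGPHOS with Cu(OAc)2·H2O and the same silane), both ligand enantiomers are tested, and the one that reinforces axial delivery is used. The fallback comes back at 11 and makes no new compound.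

**Step 10.** The most likely failure is Z→E isomerisation of the angeloyl unit during activation, or slow acylation of the hindered O1–H at 75 °C with competing hemiketal formation toward C9. The fallback sets out from 15 and builds the Z alkene on the ester instead of transferring it. O1 is esterified with 2-[bis(2,2,2-trifluoroethoxy)phosphoryl]propanoic acid (DCC, CH2Cl2, 0 °C) to give the phosphonopropanoate F8. Still–Gennari olefination (KN(SiMe3)2, 18-crown-6, acetaldehyde, THF, −78 °C) then forms the Z-trisubstituted enoate. The fallback comes back at 18.

**Step 11.** The most likely failure is modest catalyst control, because the alkenyl and CH2 substituents of the acyclic ketone differ less in size than in the ring case, so the 9S epimer would form alongside 19. The fallback sets out from 18. Luche reduction gives 19 together with the 9S alcohol F9, and the two are separated. F9 undergoes Mitsunobu reaction with acetic acid (PPh3, DIAD) with inversion to the 9R acetate F10. Desilylation with buffered HF·pyridine gives the C4 alcohol F11, and acetylation of O4 comes back to the route at 21. The 9R portion continues through steps 12 and 13.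

## Further compounds

F1 | step 6 | (1R,6S)-3-methyl-4-oxo-6-(prop-1-en-2-yl)cyclohex-2-en-1-yl (2E)-octa-2,7-dienoate | C=CCCC/C=C/C(=O)O[C@@H]1C=C(C)C(=O)C[C@H]1C(C)=C
F2 | step 6 | (1R,4R,6S)-4-hydroxy-3-methyl-6-(prop-1-en-2-yl)cyclohex-2-en-1-yl (2E)-octa-2,7-dienoate | C=CCCC/C=C/C(=O)O[C@@H]1C=C(C)[C@H](O)C[C@H]1C(C)=C
F3 | step 6 | (1R,4R,6S)-4-[(tert-butyldimethylsilyl)oxy]-3-methyl-6-(prop-1-en-2-yl)cyclohex-2-en-1-yl (2E)-octa-2,7-dienoate | C=CCCC/C=C/C(=O)O[C@@H]1C=C(C)[C@H](O[Si](C)(C)C(C)(C)C)C[C@H]1C(C)=C
F4 | step 2 | 6-methyl-8-(prop-1-en-2-yl)-1-(trimethylsilyloxy)-2,3-dioxabicyclo[2.2.2]oct-5-ene (peroxide bridge anti to the isopropenyl group) | O2[C@@H]1C=C(C)[C@@](O2)(O[Si](C)(C)C)C[C@H]1C(C)=C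
F5 | step 2 | (4R,5S)-4-hydroperoxy-2-methyl-5-(prop-1-en-2-yl)cyclohex-2-en-1-one | OO[C@@H]1C=C(C)C(=O)C[C@H]1C(C)=C
F6 | step 4 | (1R,4S,6S)-4-hydroxy-3-methyl-6-(prop-1-en-2-yl)cyclohex-2-en-1-yl prop-2-enoate | C=CC(=O)O[C@@H]1C=C(C)[C@@H](O)C[C@H]1C(C)=C
F7 | step 4 | (1R,4R,6S)-4-(2-chloroacetoxy)-3-methyl-6-(prop-1-en-2-yl)cyclohex-2-en-1-yl prop-2-enoate | C=CC(=O)O[C@@H]1C=C(C)[C@H](OC(=O)CCl)C[C@H]1C(C)=C
F0 | step 7 | none | none
F8 | step 10 | (1S,4R,6S)-4-[(tert-butyldimethylsilyl)oxy]-3-methyl-6-[(2R)-6-methyl-4-oxohept-5-en-2-yl]cyclohex-2-en-1-yl 2-[bis(2,2,2-trifluoroethoxy)phosphoryl]propanoate (mixture at the phosphonate α-carbon) | CC(C(=O)O[C@@H]1C=C(C)[C@H](O[Si](C)(C)C(C)(C)C)C[C@H]1[C@H](C)CC(=O)C=C(C)C)P(=O)(OCC(F)(F)F)OCC(F)(F)F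
F9 | step 11 | (1S,4R,6S)-4-[(tert-butyldimethylsilyl)oxy]-6-[(2R,4S)-4-hydroxy-6-methylhept-5-en-2-yl]-3-methylcyclohex-2-en-1-yl (2Z)-2-methylbut-2-enoate | C/C=C(/C)C(=O)O[C@@H]1C=C(C)[C@H](O[Si](C)(C)C(C)(C)C)C[C@H]1[C@H](C)C[C@@H](C=C(C)C)O
F10 | step 11 | (1S,4R,6S)-6-[(2R,4R)-4-acetoxy-6-methylhept-5-en-2-yl]-4-[(tert-butyldimethylsilyl)oxy]-3-methylcyclohex-2-en-1-yl (2Z)-2-methylbut-2-enoate | C/C=C(/C)C(=O)O[C@@H]1C=C(C)[C@H](O[Si](C)(C)C(C)(C)C)C[C@H]1[C@H](C)C[C@H](C=C(C)C)OC(C)=O
F11 | step 11 | (1S,4R,6S)-6-[(2R,4R)-4-acetoxy-6-methylhept-5-en-2-yl]-4-hydroxy-3-methylcyclohex-2-en-1-yl (2Z)-2-methylbut-2-enoate | C/C=C(/C)C(=O)O[C@@H]1C=C(C)[C@H](O)C[C@H]1[C@H](C)C[C@H](C=C(C)C)OC(C)=O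
A1 | alternative 1 | (E)-but-2-enal | C/C=C/C=O
A2 | alternative 1 | (E)-buta-1,3-dien-1-yl acetate | CC(=O)O/C=C/C=C
A3 | alternative 1 | (1S,2R,6R)-2-acetoxy-6-methylcyclohex-3-ene-1-carbaldehyde (acetoxy cis, methyl trans to formyl) | CC(=O)O[C@@H]1C=CC[C@@H](C)[C@@H]1C=O
A4 | alternative 2 | (1S,4R,6S)-4-[(tert-butyldimethylsilyl)oxy]-3-methyl-1-[(triethylsilyl)oxy]-6-vinylcyclohex-2-ene (target numbering) | CC[Si](CC)(CC)O[C@@H]1C=C(C)[C@H](O[Si](C)(C)C(C)(C)C)C[C@H]1C=C
A5 | alternative 2 | trimethylaluminium | C[Al](C)C
A6 | alternative 2 | 3-methylbut-2-enoyl chloride | CC(C)=CC(Cl)=O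
A7 | alternative 2 | (6R)-6-{(1S,2S,5R)-5-[(tert-butyldimethylsilyl)oxy]-4-methyl-2-[(triethylsilyl)oxy]cyclohex-3-en-1-yl}-2-methylhept-2-en-4-one | CC[Si](CC)(CC)O[C@@H]1C=C(C)[C@H](O[Si](C)(C)C(C)(C)C)C[C@H]1[C@H](C)CC(=O)C=C(C)C
A8 | alternative 3 | (3R,5R)-5-[(tert-butyldimethylsilyl)oxy]-3,7-dimethyloct-6-enal | O=CC[C@H](C)C[C@H](C=C(C)C)O[Si](C)(C)C(C)(C)C
A9 | alternative 3 | but-3-en-2-one | CC(=O)C=C
A10 | alternative 3 | (4S)-4-{(2R,4R)-4-[(tert-butyldimethylsilyl)oxy]-6-methylhept-5-en-2-yl}cyclohex-2-en-1-one | O=C1CC[C@H](C=C1)[C@H](C)C[C@H](C=C(C)C)O[Si](C)(C)C(C)(C)C
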